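**Retrosynthetic overview**

- The strategy rests on C8: a secondary carbon that carries the hindered oxygen of ring B (4-allyl-2,6-dimethoxyphenyl) and lies between C9 (CH2OH) and the C7 carbinol bearing ring A (3,4,5-trimethoxyphenyl). This C9–C8–C7 array is built one carbon at a time on a chiral boronic ester.
- C7 is disconnected last: C7–OH from C7–B (oxidation, retention), C7–ring A from Grignard displacement of an α-chloro boronate (inversion), and C7–C8 from LiCHCl2 insertion.
- C8 is disconnected next, in the key step: C8–O(ring B) by aryloxide capture and C9–C8 by LiCHCl2 insertion into the (S,S)-1,2-dicyclohexylethanediol ester of (4-methoxybenzyloxymethyl)boronic acid.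
- That boronate comes from chloromethyl pinacol boronate, 4-methoxybenzyl alcohol and the (S,S)-diol.
- No ring of the target is formed; rings A and B are bought. The dioxaborolane is an auxiliary ring, made in step 3 and removed in step 8.

Key step: step 5

Assumption: the (S,S)-diol is taken to direct LiCHCl2 insertion in its usual sense, giving the (1R)-chloride when a carbon group migrates; if the sense proved opposite, the (R,R)-diol would be used. C7, C8 and C9 denote the benzylic carbinol carbon, the aryloxy carbon and the CH2OH carbon.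

**Route**

Step 1
Reactants: 1 2-(chloromethyl)-4,4,5,5-tetramethyl-1,3,2-dioxaborolane; 2 4-methoxybenzyl alcohol
Product: 4 2-[(4-methoxybenzyloxy)methyl]-4,4,5,5-tetramethyl-1,3,2-dioxaborolane, via sodium 4-methoxybenzyl oxide 3 (not isolated)
Conditions: 2, NaH, THF, 0 °C → rt; then 1, THF/DMSO, 0 °C → rt
Reagents that add atoms: none
Why: Substitution of an α-halo boronic ester by an alkoxide (Matteson-type), in which the alkoxide adds to boron and oxygen shifts from boron to the CH2 carbon with loss of chloride; no stereocentre is involved.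

Step 2
Reactants: 4 2-[(4-methoxybenzyloxy)methyl]-4,4,5,5-tetramethyl-1,3,2-dioxaborolane
Product: 5 2-[(4-methoxybenzyloxy)methyl]-1,3,6,2-dioxazaborocane (N→B coordinated diethanolamine adduct)
Conditions: HN(CH2CH2OH)2, Et2O, rt; precipitate filtered
Reagents that add atoms: diethanolamine OCCNCCO
Why: Transesterification of the pinacol ester with diethanolamine, driven by the N→B dative bond and by precipitation of the bicyclic adduct from ether, which is a standard mild way to take pinacol off an alkylboronate.

Step 3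
Reactants: 5 2-[(4-methoxybenzyloxy)methyl]-1,3,6,2-dioxazaborocane; 6 (1S,2S)-1,2-dicyclohexylethane-1,2-diol
Product: 8 (4S,5S)-4,5-dicyclohexyl-2-[(4-methoxybenzyloxy)methyl]-1,3,2-dioxaborolane, via [(4-methoxybenzyloxy)methyl]boronic acid 7 (not isolated)
Conditions: 6, Et2O/0.5 M aq HCl, rt, 30 min; MgSO4
Reagents that add atoms: none
Why: Acid hydrolysis of the diethanolamine adduct followed by boronic ester formation with the 1,2-diol in the ether layer; the amine leaves in the aqueous acid, the 4-methoxybenzyl ether tolerates brief contact with cold dilute acid, and the diol stereocentres are not touched.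

Step 4
Reactants: 9 4-allyl-2,6-dimethoxyphenol
Product: 10 sodium 4-allyl-2,6-dimethoxyphenoxide
Conditions: NaH (0.95 equiv), THF, 0 °C → rt; then diluted with DMSO and used as the solution
Reagents that add atoms: sodium hydride [Na+].[H-]
Why: Acid–base reaction in which NaH deprotonates the phenol irreversibly; a slight deficit of hydride leaves no strong base that could move the allyl double bond into conjugation once DMSO is present.

Step 5
Reactants: 8 (4S,5S)-4,5-dicyclohexyl-2-[(4-methoxybenzyloxy)methyl]-1,3,2-dioxaborolane; 10 sodium 4-allyl-2,6-dimethoxyphenoxide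
Product: 12 (4S,5S)-2-[(1S)-1-(4-allyl-2,6-dimethoxyphenoxy)-2-(4-methoxybenzyloxy)ethyl]-4,5-dicyclohexyl-1,3,2-dioxaborolane, via (1R)-chloro boronate 11 (not isolated)
Conditions: CH2Cl2, n-BuLi, THF, −100 °C; 8; ZnCl2, −100 °C → rt; pentane, salts filtered off; then 10, THF/DMSO, 0 °C → rt
Reagents that add atoms: dichloromethane ClCCl
Why: Proposed new method: LiCHCl2 adds to the boron of 8, and ZnCl2 then promotes the 1,2-shift of C9 from boron to carbon with loss of the chloride that the C2-symmetric (S,S)-diol singles out, which forms the C9–C8 bond and the (1R)-chloride 11; the aryloxide 10 next binds the boron of 11 and its oxygen shifts to C8 anti to the departing chloride, which forms the C8–O bond with inversion and gives (1S)-12. The closest known reaction type is the Matteson homologation with capture of the α-chloro boronic ester by sodium or lithium alkoxides such as benzyl oxide or 4-methoxybenzyl oxide; what is new is a less basic, di-ortho-substituted aryloxide as the group that shifts from boron to carbon. No ring is closed. The C8 stereocentre is set by the diol (reagent control in the chloride-selecting shift) and then by a stereospecific invertive shift, so it does not depend on the substrate. The step needs substitution to outrun β-elimination of the C9 alkoxide from the borate and chloride-induced epimerisation of 11; the poor leaving-group ability of the 4-methoxybenzyl oxide, the low temperature, ZnCl2 as chloride scavenger and removal of the salts before the aryloxide is added should secure this. Delivery of the hindered oxygen through boron avoids an intermolecular SN2 attack at a secondary carbon.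

Step 6
Reactants: 12 (4S,5S)-2-[(1S)-1-(4-allyl-2,6-dimethoxyphenoxy)-2-(4-methoxybenzyloxy)ethyl]-4,5-dicyclohexyl-1,3,2-dioxaborolane
Product: 13 (4S,5S)-2-[(1R,2R)-2-(4-allyl-2,6-dimethoxyphenoxy)-1-chloro-3-(4-methoxybenzyloxy)propyl]-4,5-dicyclohexyl-1,3,2-dioxaborolane
Conditions: CH2Cl2, n-BuLi, THF, −100 °C; 12; ZnCl2, −100 °C → rt; pentane/aq NH4Cl work-up, used crude at once
Reagents that add atoms: dichloromethane ClCCl
Why: Matteson homologation, in which LiCHCl2 adds to boron and ZnCl2 promotes the 1,2-shift of C8 with retention and loss of the chloride chosen by the (S,S)-diol; this sets C7 as the (1R)-chloride by reagent control as in the first cycle, α-alkoxy boronic esters being established substrates for the insertion.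

Step 7
Reactants: 13 (4S,5S)-2-[(1R,2R)-2-(4-allyl-2,6-dimethoxyphenoxy)-1-chloro-3-(4-methoxybenzyloxy)propyl]-4,5-dicyclohexyl-1,3,2-dioxaborolane; 14 5-bromo-1,2,3-trimethoxybenzene
Product: 16 (4S,5S)-2-[(1R,2S)-2-(4-allyl-2,6-dimethoxyphenoxy)-3-(4-methoxybenzyloxy)-1-(3,4,5-trimethoxyphenyl)propyl]-4,5-dicyclohexyl-1,3,2-dioxaborolane, via 3,4,5-trimethoxyphenylmagnesium bromide 15 (not isolated)
Conditions: 14, Mg, THF, rt → 40 °C; then 13, THF, −78 °C → rt
Reagents that add atoms: none
Why: Displacement of an α-chloro boronic ester by a Grignard reagent (Matteson), in which the aryl group adds to boron at −78 °C and shifts to C7 anti to chloride on warming, so C7 is inverted stereospecifically and ring A arrives on the face needed for the threo product (the change of descriptor at C8 is only a change of priorities).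

Step 8
Reactants: 16 (4S,5S)-2-[(1R,2S)-2-(4-allyl-2,6-dimethoxyphenoxy)-3-(4-methoxybenzyloxy)-1-(3,4,5-trimethoxyphenyl)propyl]-4,5-dicyclohexyl-1,3,2-dioxaborolane
Product: 17 (1R,2R)-2-(4-allyl-2,6-dimethoxyphenoxy)-3-(4-methoxybenzyloxy)-1-(3,4,5-trimethoxyphenyl)propan-1-ol
Conditions: 30% H2O2, 2 M NaOH, THF, 0 °C → rt
Reagents that add atoms: hydrogen peroxide OO
Why: Oxidation of a C–B bond by alkaline hydrogen peroxide, in which hydroperoxide adds to boron and C7 migrates to oxygen with retention to give the (7R) carbinol and release the diol for recovery; the isolated allyl double bond does not react with nucleophilic peroxide.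

Step 9
Reactants: 17 (1R,2R)-2-(4-allyl-2,6-dimethoxyphenoxy)-3-(4-methoxybenzyloxy)-1-(3,4,5-trimethoxyphenyl)propan-1-ol
Product: 18 (1R,2R)-2-(4-allyl-2,6-dimethoxyphenoxy)-1-(3,4,5-trimethoxyphenyl)propane-1,3-diol
Conditions: DDQ (1.2 equiv), CH2Cl2/pH 7 phosphate buffer, 0 °C
Reagents that add atoms: none
Why: Oxidative cleavage of a 4-methoxybenzyl ether by DDQ, in which hydride abstraction at the most electron-rich benzylic ether position and hydrolysis of the oxocarbenium ion free the C9 hydroxyl; low temperature, buffer and a small excess of oxidant should spare the allylarene and the C7 carbinol, and no stereocentre is affected.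

**Compound list**

1 | 2-(chloromethyl)-4,4,5,5-tetramethyl-1,3,2-dioxaborolane | ClCB1OC(C)(C)C(C)(C)O1 | starting material
2 | 4-methoxybenzyl alcohol | COc1ccc(CO)cc1 | starting material
3 | sodium 4-methoxybenzyl oxide | COc1ccc(C[O-])cc1.[Na+] | intermediate
4 | 2-[(4-methoxybenzyloxy)methyl]-4,4,5,5-tetramethyl-1,3,2-dioxaborolane | COc1ccc(COCB2OC(C)(C)C(C)(C)O2)cc1 | intermediate
5 | 2-[(4-methoxybenzyloxy)methyl]-1,3,6,2-dioxazaborocane | COc1ccc(COCB2OCCNCCO2)cc1 | intermediate
6 | (1S,2S)-1,2-dicyclohexylethane-1,2-diol | O[C@@H](C1CCCCC1)[C@@H](O)C1CCCCC1 | starting material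
7 | [(4-methoxybenzyloxy)methyl]boronic acid | COc1ccc(COCB(O)O)cc1 | intermediate
8 | (4S,5S)-4,5-dicyclohexyl-2-[(4-methoxybenzyloxy)methyl]-1,3,2-dioxaborolane | COc1ccc(COCB2O[C@@H](C3CCCCC3)[C@H](C3CCCCC3)O2)cc1 | intermediate
9 | 4-allyl-2,6-dimethoxyphenol | C=CCc1cc(OC)c(O)c(OC)c1 | starting material
10 | sodium 4-allyl-2,6-dimethoxyphenoxide | [Na+].[O-]c1c(OC)cc(CC=C)cc1OC | intermediate
11 | (4S,5S)-2-[(1R)-1-chloro-2-(4-methoxybenzyloxy)ethyl]-4,5-dicyclohexyl-1,3,2-dioxaborolane | COc1ccc(COC[C@H](Cl)B2O[C@@H](C3CCCCC3)[C@H](C3CCCCC3)O2)cc1 | intermediate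
12 | (4S,5S)-2-[(1S)-1-(4-allyl-2,6-dimethoxyphenoxy)-2-(4-methoxybenzyloxy)ethyl]-4,5-dicyclohexyl-1,3,2-dioxaborolane | C=CCc1cc(OC)c(O[C@H](COCc2ccc(OC)cc2)B2O[C@@H](C3CCCCC3)[C@H](C3CCCCC3)O2)c(OC)c1 | intermediate
13 | (4S,5S)-2-[(1R,2R)-2-(4-allyl-2,6-dimethoxyphenoxy)-1-chloro-3-(4-methoxybenzyloxy)propyl]-4,5-dicyclohexyl-1,3,2-dioxaborolane | C=CCc1cc(OC)c(O[C@H](COCc2ccc(OC)cc2)[C@H](Cl)B2O[C@@H](C3CCCCC3)[C@H](C3CCCCC3)O2)c(OC)c1 | intermediate
14 | 5-bromo-1,2,3-trimethoxybenzene | COc1cc(Br)cc(OC)c1OC | starting material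
15 | 3,4,5-trimethoxyphenylmagnesium bromide | COc1cc([Mg]Br)cc(OC)c1OC | intermediate
16 | (4S,5S)-2-[(1R,2S)-2-(4-allyl-2,6-dimethoxyphenoxy)-3-(4-methoxybenzyloxy)-1-(3,4,5-trimethoxyphenyl)propyl]-4,5-dicyclohexyl-1,3,2-dioxaborolane | C=CCc1cc(OC)c(O[C@H](COCc2ccc(OC)cc2)[C@@H](c2cc(OC)c(OC)c(OC)c2)B2O[C@@H](C3CCCCC3)[C@H](C3CCCCC3)O2)c(OC)c1 | intermediate
17 | (1R,2R)-2-(4-allyl-2,6-dimethoxyphenoxy)-3-(4-methoxybenzyloxy)-1-(3,4,5-trimethoxyphenyl)propan-1-ol | C=CCc1cc(OC)c(O[C@H](COCc2ccc(OC)cc2)[C@H](O)c2cc(OC)c(OC)c(OC)c2)c(OC)c1 | intermediate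
18 | (1R,2R)-2-(4-allyl-2,6-dimethoxyphenoxy)-1-(3,4,5-trimethoxyphenyl)propane-1,3-diol | C=CCc1cc(OC)c(O[C@H](CO)[C@H](O)c2cc(OC)c(OC)c(OC)c2)c(OC)c1 | target

**Step count**

Total steps: 9. Longest linear sequence: 8 steps (1 → 4 → 5 → 8 → 12 → 13 → 16 → 17 → 18); step 4 is a one-step side branch.

**Steps most likely to fail**

1. Step 5 (proposed new method). The hindered, weakly basic aryloxide may bind boron too weakly or shift too slowly. β-Elimination of the C9 alkoxide from the borate, chloride exchange that epimerises C8, or recovery of unreacted chloride could then take over. The fallback uses known chemistry, sets out from 9 and comes back at 18. O-Alkylation of 9 with bromoacetic acid (aq NaOH, reflux) should give 2-(4-allyl-2,6-dimethoxyphenoxy)acetic acid F1. Activation as the pivaloyl mixed anhydride (pivaloyl chloride, Et3N, THF, −20 °C) and acylation of lithiated (S)-4-benzyl-1,3-oxazolidin-2-one should give (4S)-3-[2-(4-allyl-2,6-dimethoxyphenoxy)acetyl]-4-benzyl-1,3-oxazolidin-2-one F2. Its Z boron enolate (Bu2BOTf, i-Pr2NEt, CH2Cl2, −78 °C) should add to 3,4,5-trimethoxybenzaldehyde through a chair transition state (Evans syn aldol) to give (4S)-4-benzyl-3-[(2S,3R)-2-(4-allyl-2,6-dimethoxyphenoxy)-3-hydroxy-3-(3,4,5-trimethoxyphenyl)propanoyl]-1,3-oxazolidin-2-one F3, in which both stereocentres have the threo arrangement of the target. LiBH4 (THF/MeOH, 0 °C) then removes the auxiliary reductively and turns the acyl carbon into C9–OH, which gives 18.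

2. Step 7. Once the aryl Grignard reagent has added to boron, the borate carries the ring B oxide on the β-carbon. Loss of boron and aryloxide by β-elimination may compete with the 1,2-aryl shift, and addition to the hindered boron may be slow. The fallback sets out from 13 and comes back at 17. Buffered oxidation of 13 (H2O2, pH 8 phosphate buffer, THF, 0 °C), in which the α-chloro carbinol formed at C7 loses HCl, should give (2R)-2-(4-allyl-2,6-dimethoxyphenoxy)-3-(4-methoxybenzyloxy)propanal F4 with C8 intact. Addition of 15 to this aldehyde after precomplexation with MgBr2·OEt2 in CH2Cl2 at −78 °C (Cram chelate through the aldehyde and C8 ether oxygens) is expected to favour the syn adduct 17; the C7 epimer would be removed by chromatography.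

3. Step 9. The oxocarbenium ion formed from the 4-methoxybenzyl ether may be trapped by the C7 hydroxyl to give a cyclic acetal, which excess oxidant can oxidise further. DDQ may also attack the C7 carbinol or the doubly activated CH2 of the allyl group. The fallback sets out from 17 and comes back at 18. Acetylation (Ac2O, pyridine, DMAP, rt) should give (1R,2R)-2-(4-allyl-2,6-dimethoxyphenoxy)-3-(4-methoxybenzyloxy)-1-(3,4,5-trimethoxyphenyl)propyl acetate F5, in which the C7 oxygen can no longer trap the cation or be oxidised. DDQ (CH2Cl2/pH 7 buffer, 0 °C) should then give (1R,2R)-2-(4-allyl-2,6-dimethoxyphenoxy)-3-hydroxy-1-(3,4,5-trimethoxyphenyl)propyl acetate F6. Methanolysis (K2CO3, MeOH, 0 °C) removes the acetyl group, wherever it sits after any migration, and gives 18.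

Further compounds
F1 | step 5 | 2-(4-allyl-2,6-dimethoxyphenoxy)acetic acid | C=CCc1cc(OC)c(OCC(=O)O)c(OC)c1
F2 | step 5 | (4S)-3-[2-(4-allyl-2,6-dimethoxyphenoxy)acetyl]-4-benzyl-1,3-oxazolidin-2-one | C=CCc1cc(OC)c(OCC(=O)N2[C@@H](Cc3ccccc3)COC2=O)c(OC)c1
F3 | step 5 | (4S)-4-benzyl-3-[(2S,3R)-2-(4-allyl-2,6-dimethoxyphenoxy)-3-hydroxy-3-(3,4,5-trimethoxyphenyl)propanoyl]-1,3-oxazolidin-2-one | C=CCc1cc(OC)c(O[C@H](C(=O)N2[C@@H](Cc3ccccc3)COC2=O)[C@H](O)c2cc(OC)c(OC)c(OC)c2)c(OC)c1
F4 | step 7 | (2R)-2-(4-allyl-2,6-dimethoxyphenoxy)-3-(4-methoxybenzyloxy)propanal | C=CCc1cc(OC)c(O[C@H](COCc2ccc(OC)cc2)C=O)c(OC)c1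
F5 | step 9 | (1R,2R)-2-(4-allyl-2,6-dimethoxyphenoxy)-3-(4-methoxybenzyloxy)-1-(3,4,5-trimethoxyphenyl)propyl acetate | C=CCc1cc(OC)c(O[C@H](COCc2ccc(OC)cc2)[C@H](OC(C)=O)c2cc(OC)c(OC)c(OC)c2)c(OC)c1
F6 | step 9 | (1R,2R)-2-(4-allyl-2,6-dimethoxyphenoxy)-3-hydroxy-1-(3,4,5-trimethoxyphenyl)propyl acetate | C=CCc1cc(OC)c(O[C@H](CO)[C@H](OC(C)=O)c2cc(OC)c(OC)c(OC)c2)c(OC)c1
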